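## The problem

Locants used throughout: ring A is the styryl-bearing dihydrobenzofuran (O1, C2, C3, C3a, C4–C7, C7a); ring B is the second one, with primed locants; a chroman-2-one is numbered O1, C2 (carbonyl), C3, C4, C4a, C5–C8, C8a.

The target is a stilbenoid trimer: two 2,3-trans-2,3-diaryl-2,3-dihydrobenzofurans joined by one single bond from C3 of ring A to C6' of ring B, with an (E)-4-hydroxystyryl group on C6 of ring A. No rings are fused, so the task is to place four aryl-bearing sp3 carbons on two electron-rich arenes. Ring A is (2R,3R) and ring B is (2'S,3'S); the two heterocycles have opposite absolute sense and are separated by a freely rotating aryl–C bond, so neither can direct the other and each needs its own external control. Within a ring, C3 can control C2, because trans is the thermodynamic arrangement and also the result of anti attack on a planar C2. The absolute problem therefore reduces to the two diarylmethine carbons C3 and C3'. The eight phenols must stay masked to the end; the stilbene is sensitive to sensitised light, hydrometalation, electrophiles and strong acid; a benzylic C2–O bond next to a para-oxygenated aryl group ionises under acid. The feature that opens the route is in ring A: the O1–C7a bond, the C3a–C3 bond and the C3 aryl group coincide with O1–C8a, C4a–C4 and the 4-aryl group of a chroman-2-one, which has one carbonyl carbon more between O1 and the future C2. C4 of that lactone is the β-carbon of a flat coumarin and can be set by asymmetric conjugate addition. An α-bromide then lets the lactone contract by hydrolysis and internal O-alkylation, leaving a carboxyl group on C2 as the handle for the last aryl group. Ring B has the same feature.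

## Retrosynthesis

**Eight O–methyl bonds.** Target 33 is traced back to its octamethyl ether 32. Methyl ethers survive enolates, hydroxide, organozinc reagents and the rhodium, iridium, palladium and nickel catalysts, and the commercial arenes already carry them. The price is one Lewis-acid cleavage at the end. That is acceptable here: both rings are the thermodynamic trans isomers, and the C6 styryl group has no nucleophilic arene within reach.

**C2–aryl bond of ring A.** 32 is cut between C2 and its 4-methoxyphenyl group to give redox-active ester 29 (from acid 28) and arylzinc 31 (from Grignard reagent 30). Cutting O1–C2 instead would leave a C2 carbinol to be set on an open chain; cutting the C3–aryl bond would give up the centre that carries the absolute information. The chosen cut removes one arene and one stereocenter. The forward step passes through a planar C2 radical, which should be arylated anti to the C3 substituent. The radical is generated thermally, not by light, to spare the stilbene.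

**O1–C2 bond of ring A (key).** Acid 28 is traced to the trans 3-bromo-4-arylchroman-2-one 26 by breaking O1–C2 and re-attaching O1 to the carboxyl carbon; the ring-opened dianion 27 is the link. The precursor has its decisive stereocenter at C4 of a six-membered lactone. The forward step needs hydroxide to open the lactone and the freed phenoxide to substitute bromide before any base removes HBr.

**C3–Br bond.** 26 comes from lactone 24 through its enolate 25. Only anti attack of an electrophilic bromine source with respect to the C4 aryl group is required, and even that is not critical because C2 is reset later.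

**C4–C6' bond between the halves.** 24 is cut into coumarin 23 and boronic acid 16. Conjugate arylation makes the bond and the stereocenter in one catalytic step and brings no hydride reagent near the stilbene. A two-stage alternative (cross-coupling to a 4-arylcoumarin, then asymmetric conjugate reduction) would need a 4-hydroxycoumarin that takes four more steps to prepare. The cost is an excess of 16, softened because protodeboronation returns 14.

**Coumarin 23.** The stilbene is cut at the aryl–vinyl bond to bromocoumarin 21 and styrene 22. The pyranone is cut at C3=C4 to salicylaldehyde 18 (through cinnamates 19 and 20), and 18 comes from commercial aldehyde 17 by removal of one ortho methyl group. The 1,3,5-pattern of ring A is bought, not built.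

**C6'–B bond.** 16 (through pinacol ester 15) is traced to arene 14, whose C6'–H is its only aromatic C–H without an ortho neighbour. Carrying fragment 1 without halogen keeps the nickel step of that fragment free of a competing aryl halide.

**Ring B.** 14 is taken apart exactly as ring A: C2'–aryl bond to ester 11 and arylzinc 13 (from 12); 11 to acid 10; O1'–C2' to bromolactone 8 (through 9); bromide to lactone 6 (through 7); the C4–aryl bond to coumarin 4 and boronic acid 5; and 4 to salicylaldehyde 1 (through 2 and 3). The antipodal ligand gives the opposite sense, and the contraction is rehearsed on 8 before it is asked of 26.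

## Roads not taken

**Alternative 1:** The ring A arene is cut at C3a–C7a, C4–C5 and C7–C7a into the styrylcyclobutenone A2 and the triisopropylsilyl ynol ether A3, whose alkyne carries C3 and C2 as an open chain. On heating, A2 opens to a vinylketene, adds to A3, and electrocyclic opening and closure give the resorcinol mono-silyl ether A1.
- Merits: the regiochemistry is fixed by the mechanism; the two ring A oxygens emerge differentiated (free OH against silyl ether), which is cleaner than the chelation-controlled demethylation used here; the stilbene arrives with A2.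
- Weak points: C3 in A3 is propargylic and doubly activated, so it must be set, anti to C2, on an acyclic chain and then survive ynol ether formation and a thermal step. A2 and A3 are each multi-step. A1 still needs desilylation, ring closure at C2 and exchange of the silyl ether.
- Comparison: the chosen plan buys the arene (17) and sets C3 on a rigid lactone by catalyst control. Alternative 1 would be the better road only if no suitably substituted benzaldehyde existed.

**Alternative 2:** Ring B is cut at C3'–C3a', reconnecting C3a' to the carbonyl carbon of the chiral-pool-derived (2S)-flavanone A5. With PhI(OAc)2 and acid in trimethyl orthoformate, the enol ether is iodinated at C3 and the electron-rich A-ring carbon shifts from C4 to C3, giving the trans ester A4.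
- Merits: C2' and the catechol ring come from a natural flavanone with no asymmetric catalyst, and the shift is stereospecific. In this respect it is better than the chosen plan, which needs a chiral rhodium catalyst for ring B.
- Weak points: A4 carries an ester, not the 3,5-dioxygenated aryl group, at C3', so a decarboxylative arylation at a doubly benzylic carbon is still owed. 5-Alkoxyflavanones racemise through the chalcone during the protection steps. Migration of the other aryl group and dehydrogenation compete. The benzyloxy group must become a carbon handle. Ring A is not addressed at all.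
- Comparison: counted out, it replaces steps 1–7 by a sequence that is no shorter. The chosen plan offers one sequence that serves both rings.

**Alternative 3:** The ring B arene is cut at C3a'–C7a', C4'–C5' and C6'–C7' into diyne A7 (an ethynyl ether and a silylalkyne tethered through C2'–C3') and the ring A alkyne A8. Cp*RuCl(cod) forms the ruthenacycle from A7, inserts A8 and releases A6, closing the benzene and the dihydrofuran together.
- Merits: it is the most convergent union, joining two finished halves. The chosen plan is inferior here, since fragment 1 must pass through five further steps after the union.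
- Weak points: A6 has silicon where the target has the C4' oxygen, and the ipso exchange needs an electrophilic halogen that the stilbene will not tolerate. The secondary benzylic ethynyl ether in A7 is thermally labile. A8 still requires the ring A stereodiad, so the ring A problem is only moved. Self-trimerisation of A8 competes.
- Comparison: the chosen plan has every oxygen in place from the first step and needs no unstable alkyne.

Key step: step 13

Assumption on the chemistry: the sense of induction of the SEGPHOS–rhodium catalyst is taken from the parent coumarin (the (R)-ligand gives the (R)-4-arylchroman-2-one in which C4a outranks the new aryl group). If the peri methoxy group reverses it, the ligand antipodes of steps 2 and 11 are exchanged.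

Remark: compounds 1, 5, 17, 22 and the Grignard solutions 12 and 30 are taken as commercial.

## Route

**Fragment 1 (ring B)**

Step 1
Reactants: 1 2-hydroxy-6-methoxybenzaldehyde
Product: 4 5-methoxycoumarin, via ethyl (E)-3-(2-hydroxy-6-methoxyphenyl)prop-2-enoate 2 (not isolated), via ethyl (Z)-3-(2-hydroxy-6-methoxyphenyl)prop-2-enoate 3 (not isolated)
Conditions: Ph3P=CHCO2Et, PhNEt2, reflux
Reagents that add atoms: ethyl (triphenylphosphoranylidene)acetate, CCOC(=O)C=P(c1ccccc1)(c1ccccc1)c1ccccc1
Why: Wittig olefination with a stabilised ylide, followed in the same pot by thermal E/Z isomerisation and lactonisation of the Z ester onto the free phenol, the standard salicylaldehyde-to-coumarin route; no stereocenter is formed.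

Step 2
Reactants: 4 5-methoxycoumarin; 5 3,5-dimethoxyphenylboronic acid
Product: 6 (4S)-4-(3,5-dimethoxyphenyl)-5-methoxychroman-2-one
Conditions: Rh(acac)(C2H4)2 (3 mol%), (S)-SEGPHOS, 5 in excess, dioxane/H2O (10:1), 60 °C
Reagents that add atoms: none
Why: Hayashi–Miyaura asymmetric conjugate arylation of a coumarin: the aryl group on monovalent rhodium migrates to C4 from the enantioface chosen by the bisphosphine, setting C4 as S, and water protonates the rhodium enolate. The peri methoxy group lies in the ring plane while the aryl group arrives perpendicular to it, and the inexpensive boronic acid is used in excess to offset protodeboronation.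

Step 3
Reactants: 6 (4S)-4-(3,5-dimethoxyphenyl)-5-methoxychroman-2-one
Product: 8 (3R,4S)-3-bromo-4-(3,5-dimethoxyphenyl)-5-methoxychroman-2-one (3,4-trans), via lithium enolate 7 (not isolated)
Conditions: LiN(SiMe3)2, THF, −78 °C; then NBS, −78 °C
Reagents that add atoms: N-bromosuccinimide, O=C1CCC(=O)N1Br
Why: Electrophilic α-bromination of a lactone lithium enolate; the bromine source should approach the face opposite the pseudoaxial C4 aryl group, giving the trans bromide. At −78 °C the aryl ester enolate does not expel phenoxide, and the enolate consumes NBS before the electron-rich arenes can.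

Step 4
Reactants: 8 (3R,4S)-3-bromo-4-(3,5-dimethoxyphenyl)-5-methoxychroman-2-one
Product: 10 (2S,3S)-3-(3,5-dimethoxyphenyl)-4-methoxy-2,3-dihydro-1-benzofuran-2-carboxylic acid (2,3-trans), via ring-opened dipotassium bromo carboxylate 9 (not isolated)
Conditions: KOH, THF/H2O, 0 °C to rt; then 1 M HCl to pH 3
Reagents that add atoms: potassium hydroxide, [K+].[OH-]
Why: Lactone hydrolysis followed by intramolecular Williamson etherification (5-exo-tet, inversion at the bromide carbon), the same ring contraction as the key step on the simpler lactone. C3 (the former C4) is not touched, and the trans bromide should give the trans acid.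

Step 5
Reactants: 10 (2S,3S)-3-(3,5-dimethoxyphenyl)-4-methoxy-2,3-dihydro-1-benzofuran-2-carboxylic acid
Product: 11 1,3-dioxoisoindolin-2-yl (2S,3S)-3-(3,5-dimethoxyphenyl)-4-methoxy-2,3-dihydro-1-benzofuran-2-carboxylate
Conditions: N-hydroxyphthalimide, DIC, DMAP (cat.), CH2Cl2, rt
Reagents that add atoms: N-hydroxyphthalimide, O=C1c2ccccc2C(=O)N1O
Why: Carbodiimide (Steglich-type) esterification to the redox-active ester; the C2 configuration is of no consequence because it is erased in step 6.

Step 6
Reactants: 11 1,3-dioxoisoindolin-2-yl (2S,3S)-3-(3,5-dimethoxyphenyl)-4-methoxy-2,3-dihydro-1-benzofuran-2-carboxylate; 12 3,4-dimethoxyphenylmagnesium bromide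
Product: 14 (2S,3S)-2-(3,4-dimethoxyphenyl)-3-(3,5-dimethoxyphenyl)-4-methoxy-2,3-dihydro-1-benzofuran (2,3-trans), via 3,4-dimethoxyphenylzinc chloride 13 (not isolated)
Conditions: 12, ZnCl2, LiCl, THF, 0 °C to rt; then 11, NiCl2(glyme) (20 mol%), 4,4'-di-tert-butyl-2,2'-bipyridine, THF/DMF, rt
Reagents that add atoms: none
Why: Transmetalation of the Grignard reagent to zinc, then nickel-catalysed decarboxylative Negishi-type arylation of the redox-active ester: single-electron reduction releases CO2 and phthalimide and leaves a planar α-oxy radical at C2. Aryl-nickel should capture and couple it on the face anti to the C3 aryl group, so C3 sets C2 as trans (2S).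

Step 7
Reactants: 14 (2S,3S)-2-(3,4-dimethoxyphenyl)-3-(3,5-dimethoxyphenyl)-4-methoxy-2,3-dihydro-1-benzofuran
Product: 16 [(2S,3S)-2-(3,4-dimethoxyphenyl)-3-(3,5-dimethoxyphenyl)-4-methoxy-2,3-dihydro-1-benzofuran-6-yl]boronic acid, via pinacol boronate 15 (not isolated)
Conditions: [Ir(OMe)(cod)]2 (1.5 mol%), 4,4'-di-tert-butyl-2,2'-bipyridine, B2pin2, THF, 80 °C; then NaIO4, NH4OAc, acetone/H2O, rt
Reagents that add atoms: bis(pinacolato)diboron, CC1(C)OB(OC1(C)C)B1OC(C)(C)C(C)(C)O1; water, O
Why: Iridium-catalysed aromatic C–H borylation is governed by sterics, and C6–H is the only aromatic C–H of 14 without an ortho substituent, so boron should enter there. Periodate cleavage of the pinacol then frees the boronic acid needed for the base-free rhodium step.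

**Fragment 2 (ring A coumarin)**

Step 8
Reactants: 17 4-bromo-2,6-dimethoxybenzaldehyde
Product: 18 4-bromo-2-hydroxy-6-methoxybenzaldehyde
Conditions: BCl3, CH2Cl2, −78 °C to rt; then H2O
Reagents that add atoms: none
Why: Chelation-controlled mono-O-demethylation ortho to a carbonyl group; once the boron phenoxide chelate has formed, the aldehyde no longer assists cleavage of the second ether, and the aryl bromide is inert.

Step 9
Reactants: 18 4-bromo-2-hydroxy-6-methoxybenzaldehyde
Product: 21 7-bromo-5-methoxycoumarin, via ethyl (E)-3-(4-bromo-2-hydroxy-6-methoxyphenyl)prop-2-enoate 19 (not isolated), via ethyl (Z)-3-(4-bromo-2-hydroxy-6-methoxyphenyl)prop-2-enoate 20 (not isolated)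
Conditions: Ph3P=CHCO2Et, PhNEt2, reflux
Reagents that add atoms: ethyl (triphenylphosphoranylidene)acetate, CCOC(=O)C=P(c1ccccc1)(c1ccccc1)c1ccccc1
Why: Same Wittig olefination–lactonisation as step 1; the aryl bromide survives the thermal conditions.

Step 10
Reactants: 21 7-bromo-5-methoxycoumarin; 22 4-methoxystyrene
Product: 23 5-methoxy-7-[(E)-2-(4-methoxyphenyl)ethenyl]coumarin
Conditions: Pd(OAc)2 (5 mol%), P(o-tol)3, Et3N, DMF, 100 °C
Reagents that add atoms: none
Why: Mizoroki–Heck reaction; aryl-palladium formed at C7–Br inserts the terminal styrene far faster than the internal, electron-poor coumarin alkene, and syn β-hydride elimination gives the E stilbene.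

**Union and ring A**

Step 11
Reactants: 23 5-methoxy-7-[(E)-2-(4-methoxyphenyl)ethenyl]coumarin; 16 [(2S,3S)-2-(3,4-dimethoxyphenyl)-3-(3,5-dimethoxyphenyl)-4-methoxy-2,3-dihydro-1-benzofuran-6-yl]boronic acid
Product: 24 (4R)-4-[(2S,3S)-2-(3,4-dimethoxyphenyl)-3-(3,5-dimethoxyphenyl)-4-methoxy-2,3-dihydro-1-benzofuran-6-yl]-5-methoxy-7-[(E)-2-(4-methoxyphenyl)ethenyl]chroman-2-one
Conditions: Rh(acac)(C2H4)2 (5 mol%), (R)-SEGPHOS, 16 added in portions, dioxane/H2O (10:1), 60 °C
Reagents that add atoms: none
Why: Hayashi–Miyaura conjugate arylation joins the fragments through C4–C6' and sets C4 as R under control of the (R)-ligand; the stereocenters of fragment 1 are too remote to interfere, and the stilbene is not an acceptor for aryl-rhodium. Boronic acid lost by protodeboronation reappears as 14 and can be returned to step 7.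

Step 12
Reactants: 24 (4R)-4-[(2S,3S)-2-(3,4-dimethoxyphenyl)-3-(3,5-dimethoxyphenyl)-4-methoxy-2,3-dihydro-1-benzofuran-6-yl]-5-methoxy-7-[(E)-2-(4-methoxyphenyl)ethenyl]chroman-2-one
Product: 26 (3S,4R)-3-bromo-4-[(2S,3S)-2-(3,4-dimethoxyphenyl)-3-(3,5-dimethoxyphenyl)-4-methoxy-2,3-dihydro-1-benzofuran-6-yl]-5-methoxy-7-[(E)-2-(4-methoxyphenyl)ethenyl]chroman-2-one (3,4-trans), via lithium enolate 25 (not isolated)
Conditions: LiN(SiMe3)2, THF, −78 °C; then NBS, −78 °C
Reagents that add atoms: N-bromosuccinimide, O=C1CCC(=O)N1Br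
Why: α-Bromination of the lactone lithium enolate as in step 3, anti to the C4 aryl group, to give the trans bromide. At −78 °C the enolate should outcompete the stilbene and the arenes for NBS, and the amide base does not remove the doubly benzylic C3'–H.

Step 13
Reactants: 26 (3S,4R)-3-bromo-4-[(2S,3S)-2-(3,4-dimethoxyphenyl)-3-(3,5-dimethoxyphenyl)-4-methoxy-2,3-dihydro-1-benzofuran-6-yl]-5-methoxy-7-[(E)-2-(4-methoxyphenyl)ethenyl]chroman-2-one
Product: 28 (2R,3R)-3-[(2S,3S)-2-(3,4-dimethoxyphenyl)-3-(3,5-dimethoxyphenyl)-4-methoxy-2,3-dihydro-1-benzofuran-6-yl]-4-methoxy-6-[(E)-2-(4-methoxyphenyl)ethenyl]-2,3-dihydro-1-benzofuran-2-carboxylic acid (2,3-trans), via ring-opened dipotassium bromo carboxylate 27 (not isolated)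
Conditions: KOH (3 equiv), THF/H2O (3:1), 0 °C to rt; then 1 M HCl to pH 3
Reagents that add atoms: potassium hydroxide, [K+].[OH-]
Why: Hydroxide adds to the activated aryl ester carbonyl of 26 and opens the lactone to the phenoxide–carboxylate 27. In 27 the phenoxide oxygen lies five atoms from the bromine-bearing carbon and displaces bromide from the rear; this forms O1–C2 and contracts the six-membered lactone to the dihydrofuran by 5-exo-tet closure, the only ring closed. The closest known reactions are the base-induced contraction of 3-halocoumarins to benzofuran-2-carboxylic acids (Perkin rearrangement) and the contraction of α-halo or α-sulfonyloxy δ-lactones to tetrahydrofuran-2-carboxylates; the second half is an intramolecular Williamson etherification of an α-bromo carboxylate. C3 of 28 is the untouched C4 of 26 and should keep its configuration, because its hydrogen, though doubly benzylic, is not acidic towards aqueous hydroxide once the carbonyl has become a carboxylate. C2 is formed with inversion at the bromide carbon, so the trans bromide should give the trans acid; this centre is provisional, since step 15 passes through a planar radical. The selectivity required is substitution over loss of HBr: in the closed lactone the trans arrangement holds Br and H4 syn, so anti elimination is geometrically barred, and in the open form the double negative charge disfavours deprotonation at the diarylmethine carbon while the phenoxide is held next to the electrophilic carbon. The stilbene, the aryl ethers and ring B are inert to aqueous hydroxide at room temperature.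

Step 14
Reactants: 28 (2R,3R)-3-[(2S,3S)-2-(3,4-dimethoxyphenyl)-3-(3,5-dimethoxyphenyl)-4-methoxy-2,3-dihydro-1-benzofuran-6-yl]-4-methoxy-6-[(E)-2-(4-methoxyphenyl)ethenyl]-2,3-dihydro-1-benzofuran-2-carboxylic acid
Product: 29 1,3-dioxoisoindolin-2-yl ester of acid 28, (2R,3R) in ring A and (2S,3S) in ring B
Conditions: N-hydroxyphthalimide, DIC, DMAP (cat.), CH2Cl2, rt
Reagents that add atoms: N-hydroxyphthalimide, O=C1c2ccccc2C(=O)N1O
Why: Carbodiimide (Steglich-type) esterification to the redox-active ester, as in step 5; neutral conditions leave the stilbene and both rings untouched.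

Step 15
Reactants: 29 1,3-dioxoisoindolin-2-yl ester of acid 28; 30 4-methoxyphenylmagnesium bromide
Product: 32 (2S,3S)-2-(3,4-dimethoxyphenyl)-3-(3,5-dimethoxyphenyl)-4-methoxy-6-{(2R,3R)-4-methoxy-2-(4-methoxyphenyl)-6-[(E)-2-(4-methoxyphenyl)ethenyl]-2,3-dihydro-1-benzofuran-3-yl}-2,3-dihydro-1-benzofuran (octamethyl ether of the target), via 4-methoxyphenylzinc chloride 31 (not isolated)
Conditions: 30, ZnCl2, LiCl, THF, 0 °C to rt; then 29, NiCl2(glyme) (20 mol%), 4,4'-di-tert-butyl-2,2'-bipyridine, THF/DMF, rt
Reagents that add atoms: none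
Why: Nickel-catalysed decarboxylative Negishi-type arylation as in step 6; the planar C2 radical should be arylated anti to the bulky C3 substituent, giving the 2,3-trans (2R,3R) ring. The radical is generated thermally, not photochemically, so the E stilbene is not sensitised.

Step 16
Reactants: 32 octamethyl ether of the target
Product: 33 4-[(2S,3S)-3-(3,5-dihydroxyphenyl)-4-hydroxy-6-{(2R,3R)-4-hydroxy-2-(4-hydroxyphenyl)-6-[(E)-2-(4-hydroxyphenyl)ethenyl]-2,3-dihydro-1-benzofuran-3-yl}-2,3-dihydro-1-benzofuran-2-yl]benzene-1,2-diol (CNP0107857.3)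
Conditions: BBr3 (excess), CH2Cl2, −78 °C to rt; then H2O
Reagents that add atoms: none
Why: Lewis-acid cleavage of aryl methyl ethers: each boron-complexed ether is demethylated by bromide and the aryl borates are hydrolysed on work-up. Both rings are the thermodynamic trans isomers at C2, so reversible ionisation of a benzylic C2–O bond should return the same configuration, and the stilbene at C6 has no nucleophilic arene within reach for cyclisation.

## Compound list

1 | 2-hydroxy-6-methoxybenzaldehyde | COc1cccc(O)c1C=O | starting material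
2 | ethyl (E)-3-(2-hydroxy-6-methoxyphenyl)prop-2-enoate (not isolated) | CCOC(=O)/C=C/c1c(O)cccc1OC | intermediate
3 | ethyl (Z)-3-(2-hydroxy-6-methoxyphenyl)prop-2-enoate (not isolated) | CCOC(=O)/C=C\c1c(O)cccc1OC | intermediate
4 | 5-methoxycoumarin | COc1cccc2oc(=O)ccc12 | intermediate
5 | 3,5-dimethoxyphenylboronic acid | COc1cc(OC)cc(B(O)O)c1 | starting material
6 | (4S)-4-(3,5-dimethoxyphenyl)-5-methoxychroman-2-one | O=C1C[C@@H](c2cc(OC)cc(OC)c2)c2c(OC)cccc2O1 | intermediate
7 | lithium (4S)-4-(3,5-dimethoxyphenyl)-5-methoxy-4H-chromen-2-olate (not isolated) | [Li]OC1=C[C@@H](c2cc(OC)cc(OC)c2)c2c(OC)cccc2O1 | intermediate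
8 | (3R,4S)-3-bromo-4-(3,5-dimethoxyphenyl)-5-methoxychroman-2-one | O=C1[C@H](Br)[C@@H](c2cc(OC)cc(OC)c2)c2c(OC)cccc2O1 | intermediate
9 | dipotassium (2R,3S)-2-bromo-3-(3,5-dimethoxyphenyl)-3-(2-methoxy-6-oxidophenyl)propanoate (not isolated) | [K+].[K+].[O-]C(=O)[C@H](Br)[C@@H](c1cc(OC)cc(OC)c1)c1c(OC)cccc1[O-] | intermediate
10 | (2S,3S)-3-(3,5-dimethoxyphenyl)-4-methoxy-2,3-dihydro-1-benzofuran-2-carboxylic acid | OC(=O)[C@H]1Oc2cccc(OC)c2[C@@H]1c1cc(OC)cc(OC)c1 | intermediate
11 | 1,3-dioxoisoindolin-2-yl (2S,3S)-3-(3,5-dimethoxyphenyl)-4-methoxy-2,3-dihydro-1-benzofuran-2-carboxylate | O=C(ON1C(=O)c2ccccc2C1=O)[C@H]1Oc2cccc(OC)c2[C@@H]1c1cc(OC)cc(OC)c1 | intermediate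
12 | 3,4-dimethoxyphenylmagnesium bromide | COc1ccc([Mg]Br)cc1OC | starting material
13 | 3,4-dimethoxyphenylzinc chloride (not isolated) | COc1ccc([Zn]Cl)cc1OC | intermediate
14 | (2S,3S)-2-(3,4-dimethoxyphenyl)-3-(3,5-dimethoxyphenyl)-4-methoxy-2,3-dihydro-1-benzofuran | COc1cccc2O[C@H](c3ccc(OC)c(OC)c3)[C@@H](c3cc(OC)cc(OC)c3)c12 | intermediate
15 | 2-[(2S,3S)-2-(3,4-dimethoxyphenyl)-3-(3,5-dimethoxyphenyl)-4-methoxy-2,3-dihydro-1-benzofuran-6-yl]-4,4,5,5-tetramethyl-1,3,2-dioxaborolane (not isolated) | COc1cc(B3OC(C)(C)C(C)(C)O3)cc2O[C@H](c3ccc(OC)c(OC)c3)[C@@H](c3cc(OC)cc(OC)c3)c12 | intermediate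
16 | [(2S,3S)-2-(3,4-dimethoxyphenyl)-3-(3,5-dimethoxyphenyl)-4-methoxy-2,3-dihydro-1-benzofuran-6-yl]boronic acid | COc1cc(B(O)O)cc2O[C@H](c3ccc(OC)c(OC)c3)[C@@H](c3cc(OC)cc(OC)c3)c12 | intermediate
17 | 4-bromo-2,6-dimethoxybenzaldehyde | COc1cc(Br)cc(OC)c1C=O | starting material
18 | 4-bromo-2-hydroxy-6-methoxybenzaldehyde | COc1cc(Br)cc(O)c1C=O | intermediate
19 | ethyl (E)-3-(4-bromo-2-hydroxy-6-methoxyphenyl)prop-2-enoate (not isolated) | CCOC(=O)/C=C/c1c(O)cc(Br)cc1OC | intermediate
20 | ethyl (Z)-3-(4-bromo-2-hydroxy-6-methoxyphenyl)prop-2-enoate (not isolated) | CCOC(=O)/C=C\c1c(O)cc(Br)cc1OC | intermediate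
21 | 7-bromo-5-methoxycoumarin | COc1cc(Br)cc2oc(=O)ccc12 | intermediate
22 | 4-methoxystyrene | C=Cc1ccc(OC)cc1 | starting material
23 | 5-methoxy-7-[(E)-2-(4-methoxyphenyl)ethenyl]coumarin | COc1ccc(/C=C/c2cc(OC)c3ccc(=O)oc3c2)cc1 | intermediate
24 | (4R)-4-[(2S,3S)-2-(3,4-dimethoxyphenyl)-3-(3,5-dimethoxyphenyl)-4-methoxy-2,3-dihydro-1-benzofuran-6-yl]-5-methoxy-7-[(E)-2-(4-methoxyphenyl)ethenyl]chroman-2-one | COc1ccc(/C=C/c2cc(OC)c3c(c2)OC(=O)C[C@@H]3c2cc(OC)c3c(c2)O[C@H](c2ccc(OC)c(OC)c2)[C@H]3c2cc(OC)cc(OC)c2)cc1 | intermediate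
25 | lithium enolate of 24 (not isolated) | COc1ccc(/C=C/c2cc(OC)c3c(c2)OC(O[Li])=C[C@@H]3c2cc(OC)c3c(c2)O[C@H](c2ccc(OC)c(OC)c2)[C@H]3c2cc(OC)cc(OC)c2)cc1 | intermediate
26 | (3S,4R)-3-bromo-4-[(2S,3S)-2-(3,4-dimethoxyphenyl)-3-(3,5-dimethoxyphenyl)-4-methoxy-2,3-dihydro-1-benzofuran-6-yl]-5-methoxy-7-[(E)-2-(4-methoxyphenyl)ethenyl]chroman-2-one | COc1ccc(/C=C/c2cc(OC)c3c(c2)OC(=O)[C@@H](Br)[C@@H]3c2cc(OC)c3c(c2)O[C@H](c2ccc(OC)c(OC)c2)[C@H]3c2cc(OC)cc(OC)c2)cc1 | intermediate
27 | dipotassium (2S,3R)-2-bromo-3-[(2S,3S)-2-(3,4-dimethoxyphenyl)-3-(3,5-dimethoxyphenyl)-4-methoxy-2,3-dihydro-1-benzofuran-6-yl]-3-{2-methoxy-6-oxido-4-[(E)-2-(4-methoxyphenyl)ethenyl]phenyl}propanoate (not isolated) | COc1ccc(/C=C/c2cc(OC)c(c([O-])c2)[C@H]([C@H](Br)C([O-])=O)c2cc(OC)c3c(c2)O[C@H](c2ccc(OC)c(OC)c2)[C@H]3c2cc(OC)cc(OC)c2)cc1.[K+].[K+] | intermediate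
28 | (2R,3R)-3-[(2S,3S)-2-(3,4-dimethoxyphenyl)-3-(3,5-dimethoxyphenyl)-4-methoxy-2,3-dihydro-1-benzofuran-6-yl]-4-methoxy-6-[(E)-2-(4-methoxyphenyl)ethenyl]-2,3-dihydro-1-benzofuran-2-carboxylic acid | COc1ccc(/C=C/c2cc(OC)c3c(c2)O[C@@H](C(=O)O)[C@@H]3c2cc(OC)c3c(c2)O[C@H](c2ccc(OC)c(OC)c2)[C@H]3c2cc(OC)cc(OC)c2)cc1 | intermediate
29 | 1,3-dioxoisoindolin-2-yl ester of acid 28 | COc1ccc(/C=C/c2cc(OC)c3c(c2)O[C@@H](C(=O)ON2C(=O)c4ccccc4C2=O)[C@@H]3c2cc(OC)c3c(c2)O[C@H](c2ccc(OC)c(OC)c2)[C@H]3c2cc(OC)cc(OC)c2)cc1 | intermediate
30 | 4-methoxyphenylmagnesium bromide | COc1ccc([Mg]Br)cc1 | starting material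
31 | 4-methoxyphenylzinc chloride (not isolated) | COc1ccc([Zn]Cl)cc1 | intermediate
32 | (2S,3S)-2-(3,4-dimethoxyphenyl)-3-(3,5-dimethoxyphenyl)-4-methoxy-6-{(2R,3R)-4-methoxy-2-(4-methoxyphenyl)-6-[(E)-2-(4-methoxyphenyl)ethenyl]-2,3-dihydro-1-benzofuran-3-yl}-2,3-dihydro-1-benzofuran | COc1ccc(/C=C/c2cc(OC)c3c(c2)O[C@@H](c2ccc(OC)cc2)[C@@H]3c2cc(OC)c3c(c2)O[C@H](c2ccc(OC)c(OC)c2)[C@H]3c2cc(OC)cc(OC)c2)cc1 | intermediate
33 | 4-[(2S,3S)-3-(3,5-dihydroxyphenyl)-4-hydroxy-6-{(2R,3R)-4-hydroxy-2-(4-hydroxyphenyl)-6-[(E)-2-(4-hydroxyphenyl)ethenyl]-2,3-dihydro-1-benzofuran-3-yl}-2,3-dihydro-1-benzofuran-2-yl]benzene-1,2-diol | Oc1ccc(/C=C/c2cc(O)c3c(c2)O[C@@H](c2ccc(O)cc2)[C@@H]3c2cc(O)c3c(c2)O[C@H](c2ccc(O)c(O)c2)[C@H]3c2cc(O)cc(O)c2)cc1 | target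

## Step count and least certain steps

Total: 16 steps. Longest linear sequence: 13 steps (steps 1–7, then 11–16); steps 8–10 form the short branch.

**Step 13 (key step).** The most likely failure is loss of HBr instead of substitution. It could occur by E2 in the open dianion 27, where some rotamers place the doubly benzylic hydrogen anti to bromide, or after epimerisation of 26 to the cis bromide; either way the carbon skeleton falls back to a coumarin. Fallback: close O1–C2 by Mitsunobu etherification instead of bromide displacement. Setting out from 24, the lithium enolate (LiN(SiMe3)2, −78 °C) is hydroxylated with 2-(phenylsulfonyl)-3-phenyloxaziridine, anti to the C4 aryl group, to the trans 3-hydroxy lactone F1. Methanolysis (MeOH, Et3N) opens it to the hydroxy ester phenol F2. PPh3 and diisopropyl azodicarboxylate activate the secondary alcohol, and the phenol displaces it with inversion (5-exo-tet) to give the methyl ester F3. LiOH in THF/H2O returns to 28.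

**Step 11.** The most likely failure is protodeboronation of 16 outrunning insertion of the electron-rich, peri-substituted coumarin 23, which would consume the fragment without forming the bond; erosion of face selectivity is the second concern. Fallback: separate bond formation from stereo-induction. Setting out from 18, excess MeMgBr gives the carbinol F4, and MnO2 oxidises it to the hydroxyacetophenone F5. A Heck reaction with 22 (Pd(OAc)2, P(o-tol)3, Et3N) gives the stilbene ketone F6. NaH and diethyl carbonate in hot toluene close the 4-hydroxycoumarin F7, and Tf2O/Et3N gives the triflate F8. Suzuki coupling with 16 (Pd(PPh3)4, K3PO4, dioxane) gives the 4-arylcoumarin F9. Asymmetric conjugate reduction with copper hydride (Cu(OAc)2, the DTBM-SEGPHOS antipode that gives the 4R lactone, diethoxymethylsilane, t-BuOH, toluene) then arrives at 24.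

**Step 15.** The most likely failure is poor facial selectivity when the planar C2 radical is captured and coupled, because the directing C3 substituent is a freely rotating aryl group; the cis ring would form alongside the trans one. Fallback: thermodynamic control in place of kinetic control. Setting out from 29, the coupling is run without regard to the ratio. The cis isomer F10 in the mixture is then equilibrated with CF3CO2H in CH2Cl2, through reversible heterolysis of the O1–C2 bond to the 4-methoxybenzylic cation and reclosure, to the trans compound 32.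

**Step 16.** The most likely failure is acid-driven damage during the eightfold cleavage: addition of HBr to the electron-rich stilbene or its cationic oligomerisation, together with incomplete demethylation. Fallback: nucleophilic dealkylation under basic, aprotic conditions (sodium ethanethiolate, DMF, 130 °C). Thiolate attacks each methyl group by SN2, and neither a carbocation nor HBr is present. It sets out from 32 and arrives at 33 with no new isolated compound.

## Further compounds

F1 | step 13 | (3S,4R)-3-hydroxy-4-[(2S,3S)-2-(3,4-dimethoxyphenyl)-3-(3,5-dimethoxyphenyl)-4-methoxy-2,3-dihydro-1-benzofuran-6-yl]-5-methoxy-7-[(E)-2-(4-methoxyphenyl)ethenyl]chroman-2-one | COc1ccc(/C=C/c2cc(OC)c3c(c2)OC(=O)[C@@H](O)[C@@H]3c2cc(OC)c3c(c2)O[C@H](c2ccc(OC)c(OC)c2)[C@H]3c2cc(OC)cc(OC)c2)cc1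
F2 | step 13 | methyl (2S,3R)-2-hydroxy-3-[(2S,3S)-2-(3,4-dimethoxyphenyl)-3-(3,5-dimethoxyphenyl)-4-methoxy-2,3-dihydro-1-benzofuran-6-yl]-3-{2-hydroxy-6-methoxy-4-[(E)-2-(4-methoxyphenyl)ethenyl]phenyl}propanoate | COc1ccc(/C=C/c2cc(OC)c(c(O)c2)[C@H]([C@H](O)C(=O)OC)c2cc(OC)c3c(c2)O[C@H](c2ccc(OC)c(OC)c2)[C@H]3c2cc(OC)cc(OC)c2)cc1
F3 | step 13 | methyl ester of acid 28, (2R,3R) in ring A | COc1ccc(/C=C/c2cc(OC)c3c(c2)O[C@@H](C(=O)OC)[C@@H]3c2cc(OC)c3c(c2)O[C@H](c2ccc(OC)c(OC)c2)[C@H]3c2cc(OC)cc(OC)c2)cc1
F4 | step 11 | 5-bromo-2-(1-hydroxyethyl)-3-methoxyphenol (racemic) | CC(O)c1c(O)cc(Br)cc1OC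
F5 | step 11 | 1-(4-bromo-2-hydroxy-6-methoxyphenyl)ethan-1-one | CC(=O)c1c(O)cc(Br)cc1OC
F6 | step 11 | 1-{2-hydroxy-6-methoxy-4-[(E)-2-(4-methoxyphenyl)ethenyl]phenyl}ethan-1-one | CC(=O)c1c(O)cc(/C=C/c2ccc(OC)cc2)cc1OC
F7 | step 11 | 4-hydroxy-5-methoxy-7-[(E)-2-(4-methoxyphenyl)ethenyl]coumarin | COc1ccc(/C=C/c2cc(OC)c3c(O)cc(=O)oc3c2)cc1
F8 | step 11 | 5-methoxy-7-[(E)-2-(4-methoxyphenyl)ethenyl]-2-oxo-2H-chromen-4-yl trifluoromethanesulfonate | COc1ccc(/C=C/c2cc(OC)c3c(OS(=O)(=O)C(F)(F)F)cc(=O)oc3c2)cc1
F9 | step 11 | 4-[(2S,3S)-2-(3,4-dimethoxyphenyl)-3-(3,5-dimethoxyphenyl)-4-methoxy-2,3-dihydro-1-benzofuran-6-yl]-5-methoxy-7-[(E)-2-(4-methoxyphenyl)ethenyl]coumarin | COc1ccc(/C=C/c2cc(OC)c3c(c2)oc(=O)cc3-c2cc(OC)c3c(c2)O[C@H](c2ccc(OC)c(OC)c2)[C@H]3c2cc(OC)cc(OC)c2)cc1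
F10 | step 15 | C2 epimer of 32, (2S,3R) in ring A (2,3-cis) | COc1ccc(/C=C/c2cc(OC)c3c(c2)O[C@H](c2ccc(OC)cc2)[C@@H]3c2cc(OC)c3c(c2)O[C@H](c2ccc(OC)c(OC)c2)[C@H]3c2cc(OC)cc(OC)c2)cc1
F0 | step 16 | none | none
A1 | alternative 1 | 2-{2-(tert-butyldimethylsilyloxy)-1-[(2S,3S)-2-(3,4-dimethoxyphenyl)-3-(3,5-dimethoxyphenyl)-4-methoxy-2,3-dihydro-1-benzofuran-6-yl]-2-(4-methoxyphenyl)ethyl}-5-[(E)-2-(4-methoxyphenyl)ethenyl]-3-(triisopropylsilyloxy)phenol, side chain configured as in the SMILES | Oc1cc(/C=C/c2ccc(OC)cc2)cc(O[Si](C(C)C)(C(C)C)C(C)C)c1[C@@H](c1cc(OC)c2c(c1)O[C@H](c1ccc(OC)c(OC)c1)[C@H]2c1cc(OC)cc(OC)c1)[C@@H](O[Si](C)(C)C(C)(C)C)c1ccc(OC)cc1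
A2 | alternative 1 | 3-[(E)-2-(4-methoxyphenyl)ethenyl]cyclobut-2-en-1-one | O=C1C=C(/C=C/c2ccc(OC)cc2)C1
A3 | alternative 1 | triisopropylsilyl ynol ether carrying the C3–C2 chain, configured as in the SMILES | CC(C)[Si](C(C)C)(C(C)C)OC#C[C@@H](c1cc(OC)c2c(c1)O[C@H](c1ccc(OC)c(OC)c1)[C@H]2c1cc(OC)cc(OC)c1)[C@@H](O[Si](C)(C)C(C)(C)C)c1ccc(OC)cc1
A4 | alternative 2 | methyl (2S,3S)-6-(benzyloxy)-2-[3,4-bis(methanesulfonyloxy)phenyl]-4-methoxy-2,3-dihydro-1-benzofuran-3-carboxylate | c1ccccc1COc1cc(OC)c2c(c1)O[C@H](c1ccc(OS(C)(=O)=O)c(OS(C)(=O)=O)c1)[C@H]2C(=O)OC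
A5 | alternative 2 | (2S)-7-(benzyloxy)-2-[3,4-bis(methanesulfonyloxy)phenyl]-5-methoxychroman-4-one | O=C1C[C@@H](c2ccc(OS(C)(=O)=O)c(OS(C)(=O)=O)c2)Oc2cc(OCc3ccccc3)cc(OC)c12
A6 | alternative 3 | analogue of 32 with trimethylsilyl in place of methoxy at C4' | COc1ccc(/C=C/c2cc(OC)c3c(c2)O[C@@H](c2ccc(OC)cc2)[C@@H]3c2cc([Si](C)(C)C)c3c(c2)O[C@H](c2ccc(OC)c(OC)c2)[C@H]3c2cc(OC)cc(OC)c2)cc1
A7 | alternative 3 | ethynyl ether of 1-(3,4-dimethoxyphenyl)-2-(3,5-dimethoxyphenyl)-4-(trimethylsilyl)but-3-yn-1-ol, configured as in the SMILES | C#CO[C@H](c1ccc(OC)c(OC)c1)[C@H](C#C[Si](C)(C)C)c1cc(OC)cc(OC)c1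
A8 | alternative 3 | trans-3-ethynyl-4-methoxy-2-(4-methoxyphenyl)-6-[(E)-2-(4-methoxyphenyl)ethenyl]-2,3-dihydro-1-benzofuran, configured as in the SMILES | COc1ccc(/C=C/c2cc(OC)c3c(c2)O[C@@H](c2ccc(OC)cc2)[C@@H]3C#C)cc1
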